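## Structural features

Conneotricone is an achiral depsidone. Two benzene rings, ring A and ring B, are joined twice: by an aryl ester (ring A carbonyl carbon to a ring B oxygen) and by a diaryl ether on the neighbouring carbons, which closes a seven-membered dibenzo[b,e][1,4]dioxepin-11-one. Ring B also carries a fused γ-lactone (a phthalide). There is no stereocentre, so every selectivity question is one of regiochemistry or chemoselectivity.

Ring A has five substituents (methyl, hydroxyl, carboxylic acid, ether oxygen, ester carbonyl). Ring B is fully substituted (ester oxygen, hydroxymethyl, hydroxyl, lactone carbonyl, lactone methylene, ether oxygen).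

The fragile groups are:
- the seven-membered aryl ester, which opens with alkoxides, amines or hydroxide;
- the ring A carboxylic acid flanked by two oxygens, which can decarboxylate;
- the benzylic alcohol between two oxygenated carbons, which can ionise or give an ortho-quinone methide;
- the phthalide, which opens reversibly in base.

The real difficulty is the diaryl ether between two fully flanked carbons inside the seven-membered ring, together with telling apart two phenols and two benzylic carbons on ring B.

The key step exploits the resorcylate pattern of ring A. The carbon bearing the ester carbonyl lies between the methyl-bearing carbon and an oxygen-bearing carbon. A second oxygen sits meta to the first, and the carboxyl carbon lies between the two. This is the folding pattern of a 3,5,7-triketo ester with a carboxyl on C4, so ring A can be grown on the ring B oxygen instead of being made by substitution of an arene.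

## Logic of the disconnections

**18 from 16.** The last cuts are three oxygen–protecting-group bonds: O–CH3 at the chelated ring B phenol, O–CH2Ph at the ring A carboxyl and O–Si at the benzylic alcohol. They come last because the free acid, free benzylic alcohol and free chelated phenol are the groups most likely to disturb ring formation. All three fall to one boron Lewis acid that attacks chelated positions, followed by dilute aqueous acid, and neither opens the seven-membered ester. The gain is that everything before 18 is lipophilic and carries no acidic proton other than phenols. The demand is that the benzylic oxygen is not exchanged for halide and that no nucleophile meets the aryl ester.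

**16 from 15.** The ring B carbon–oxygen bond of the diaryl ether is cut. This opens the seven-membered ring and leaves an aryl bromide next to the ester oxygen on ring B and a phenol next to the ester carbonyl on ring A. Cutting the ether and not the ester keeps the rings tethered, so the C–O coupling between two crowded positions is intramolecular. The gain is an open depside whose ring A can be built directly on ring B. The demand is a copper-mediated closure that tolerates an aryl ester and two free phenols, only one of which can reach the bromide.

**15 from 4 and 12.** Two bonds are cut: the ester C–O bond between the ring A carbonyl and the ring B oxygen, and the ring A C–C bond between the carbon carrying that carbonyl and the methyl-bearing carbon. Ring A unfolds into an eight-carbon 3,5,7-triketo ester chain with a carboxyl on C4, masked as acylketene precursor 4, and ring B is reduced to phenol 12. This is the largest gain of the route: ring A needs no aromatic substitution, and the hydroxyl for the later ether closure appears next to the new ester automatically. The demands are three: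
- the ketene from 4 must be caught by a phenol flanked by bromine and a silyloxymethyl group;
- the chain must close in the aldol sense and not the Claisen sense;
- the spectator ester on C4 must survive 110 °C. It is therefore a benzyl ester, because a tert-butyl β-keto ester would itself eliminate to a ketene at that temperature.

**4 from 1 through 3 and 2.** Three C–C bonds are cut in turn: the diketone bond (4 to 3), the acetyl bond (3 to 2) and the carboxyl bond (2 to 1). Each cut removes an acyl group from the nucleophilic carbon of an enolate, so all three forward steps are enolate acylations on one commodity reagent. The gain is a short linear branch. The demand is regiocontrol: the first two acylations must occur at the exocyclic γ-carbon and the third at the terminal methyl of a dianion, and 4 must be handled without base or silica.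

**12 from 9 through 11.** The O–Si bond, the lactone C–O bond and the benzylic C–O bond are cut back to two benzylic C–Br bonds. Phthalide and hydroxymethyl group thus both come from bromomethyl groups, one of which sits next to the methyl ester. The gain is that both benzylic carbons are oxidised in one operation and are then differentiated by position alone, since only one can lactonise. The demand is hydrolysis while the neighbouring phenol is still masked, then unmasking, then silylation of the primary alcohol beside the phenol.

**9 from 5 through 8, 7 and 6.** The benzylic C–Br bonds are cut to C–H (9 to 8), then O–CH3 (8 to 7), O–acetyl (7 to 6) and the ring C–Br bond (6 to 5). Bromine goes on the ring first: the single free position is ortho and para to the two hydroxyls, and a fully substituted ring cannot be brominated during the later radical step. The phenols are told apart by hydrogen bonding. The one next to the ester is the less reactive, so the other is acetylated and the chelated one is then methylated. The gain is that 5 already contains every ring B carbon. The demand is a methylation that leaves the aryl acetate in place and a radical bromination that stops at one bromine per methyl group.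

## Other disconnections considered

**Alternative 1:** 
- **Cut:** through ring B. The bond between the silyloxymethyl-bearing carbon and the methoxy-bearing carbon and the bond between the ester-bearing carbon and the acetoxymethyl-bearing carbon are broken. This leaves the 1,3-bis(silyl enol ether) A1 and the three-carbon dielectrophile A2, an α-oxo ketene acetal that already carries protected ring A as its 2-aryloxy group.
- **Forward key step:** TiCl4 would promote a formal (3+3) cyclocondensation. The terminal diene carbon adds to the ketene acetal carbon (vinylogous Mukaiyama-type addition, loss of methanol), the ester-bearing carbon condenses with the ketone (Mukaiyama aldol), and aromatisation gives salicylate A3 with the diaryl ether in place.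
- **In favour:** the diaryl ether, the hardest bond of the target, is made by O-alkylation before ring B exists, so no C–O coupling at a hexasubstituted arene is needed. On this point A3 is better than 15. All six ring B substituents are fixed by the acyclic partners, and the lactone methylene arrives already oxidised, so no benzylic bromination is needed (also better).
- **Against it here:**
  - A2 requires alkylation of a phenol flanked by two esters, and it contains an acid-sensitive ketene acetal next to an α-acetoxy ketone.
  - The Lewis acid has to spare a silyl ether, a benzyl ether, a benzyl ester and the acetal.
  - The regiochemistry depends on the diene terminus choosing the acetal carbon over the ketone.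
  - In A3 the oxygen that must become the depsidone ester oxygen is a non-chelated methyl ether, while the chelated position is free. A demethylation without a directing handle, a selective hydrolysis of the hindered ring A methyl ester and a seven-membered lactonisation would still lie ahead.
- **Comparison:** structurally both plans build one arene onto the other. Mechanistically the alternative is a Lewis-acid cascade on sensitive partners, against a neutral thermal capture and mild base in the chosen plan. In step count the two are about equal up to the key step, but the alternative should need roughly twice as many operations afterwards as the two that follow 15.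

**Alternative 2:** 
- **Cut:** the lactone methylene is removed. The aryl–CH2 bond and the CH2–O bond of the phthalide are broken, leading to depsidone acid A4 with one free ortho C–H and dibromomethane as the one-carbon unit.
- **Forward key step:** Pd(OAc)2 (divalent palladium) with a phosphate base in hot dibromomethane would effect carboxylate-directed ortho C–H palladation and alkylation, and the carboxylate would displace the second bromide to close the lactone, giving A5.
- **In favour:** only one ortho C–H exists, so the regiochemistry is unambiguous. Ring B would need one benzylic oxidation instead of two, which removes the double radical bromination and the differentiation of two methyl groups. On this point the alternative is better than the chosen plan. The step is catalytic and adds the last ring atom late.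
- **Against it here:**
  - The cut simplifies only the phthalide, the easiest ring. The diaryl ether and ester between two crowded rings must be made beforehand by other means.
  - An extra ring B carboxyl has to be kept distinct from the ring A benzyl ester.
  - Carboxylate and bromide nucleophiles near 140 °C endanger the seven-membered aryl ester, the benzyl ester and the benzylic silyl ether.
  - Palladation must occur beside the ether oxygen on an almost fully substituted ring.
- **Comparison:** structurally it leaves the core problem untouched. Mechanistically it places a demanding C–H functionalisation on the most advanced intermediate, whereas the chosen plan places its uncertain bond formations at the fragment union. In step economy it is equal at best: about two steps saved on ring B are spent on the differentiated acid.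

**Alternative 3:** 
- **Cut:** ring B and the lactone are dismantled to a linear triyne. The bond between the two lactone-bearing ring carbons, the bond between the silyl-bearing and the silyloxymethyl-bearing carbons and the ester C–O bond are broken, leaving the 2,4-diynyl propiolate A6 and ring A acid A8.
- **Forward key step:** heating A6 would trigger a hexadehydro-Diels–Alder cycloisomerisation to benzyne A7, fused to the butenolide. The carboxylic acid of A8 would add across the strained bond, oxygen at the carbon next to the silyloxymethyl group, to give depside A9.
- **In favour:** two rings and three skeletal bonds would form in one metal-free thermal step, against one ring and two bonds in the chosen key step. In convergence and bond economy of the key step the alternative is the better. A6 needs only alkyne couplings and an esterification, and ring B needs no aromatic substitution.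
- **Against it here:**
  - In A9 the carbon that must carry the ether oxygen is C–H and the carbon that must carry the hydroxyl is C–Si.
  - The seven-membered ether would have to be closed by oxidative C–H etherification, for which no dependable method exists on such a ring.
  - The silicon-to-oxygen exchange (Tamao–Fleming conditions, fluoride and peroxide) threatens the aryl ester and the lactone.
  - The regiochemistry of the acid addition rests on aryne distortion alone, and the phenols of A8 may compete.
- **Comparison:** structurally A9 is a depside like 15 but lacks the halogen handle that makes the ether closure of the chosen plan a known reaction. Mechanistically both key steps are thermal and neutral, so they are equal in functional-group tolerance. In step economy the gain before the key step should be lost, and more, after it.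

Key step: step 10

Remark on the chemistry: the stated structures of the ring B phenol, the depside and the target were compared position by position and agree, so no connectivity was changed. The only design change is that the spectator ester of the polyketide chain is a benzyl ester and not a tert-butyl ester. A tert-butyl β-keto ester loses tert-butanol near 100–110 °C to give an acylketene of its own (the property that makes tert-butyl acetoacetate a thermal acetoacetylating agent), which would compete with the dioxinone fragmentation. Atraric acid and 2,2,6-trimethyl-4H-1,3-dioxin-4-one are assumed to be purchased.

Step 1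
Reactants: 1 2,2,6-trimethyl-4H-1,3-dioxin-4-one
Product: 2 benzyl 2-(2,2-dimethyl-4-oxo-4H-1,3-dioxin-6-yl)acetate
Conditions: LiHMDS (2.1 equiv), THF, −78 °C; CbzCl; aq. NH4Cl
Reagents that add atoms: benzyl chloroformate, O=C(Cl)OCc1ccccc1
Why: The lithium dienolate of 1 is acylated at the γ-carbon (the former methyl group) by the chloroformate, a vinylogous Claisen-type C-acylation known for this dienolate. The second equivalent of base takes up the more acidic product proton and prevents double acylation.

Step 2
Reactants: 2 benzyl 2-(2,2-dimethyl-4-oxo-4H-1,3-dioxin-6-yl)acetate
Product: 3 benzyl 2-(2,2-dimethyl-4-oxo-4H-1,3-dioxin-6-yl)-3-oxobutanoate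
Conditions: LiHMDS (2.1 equiv), THF, −78 °C; AcCl (1.0 equiv); aq. NH4Cl
Reagents that add atoms: acetyl chloride, CC(=O)Cl
Why: The extended enolate of 2 (ester plus vinylogous ester) is C-acylated at the same exocyclic carbon, as acyl chlorides do with dioxinone dienolates. The product stays as its stabilised enolate until the quench, so it is not acylated again.

Step 3
Reactants: 3 benzyl 2-(2,2-dimethyl-4-oxo-4H-1,3-dioxin-6-yl)-3-oxobutanoate
Product: 4 benzyl 2-(2,2-dimethyl-4-oxo-4H-1,3-dioxin-6-yl)-3,5-dioxohexanoate (diketo dioxinone)
Conditions: LDA (2.3 equiv), THF, −78 → −40 °C; MeC(O)N(OMe)Me; 1 M HCl, −78 °C
Reagents that add atoms: N-methoxy-N-methylacetamide, CON(C)C(C)=O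
Why: Double deprotonation gives a dianion (central tricarbonyl-stabilised anion plus terminal methyl carbanion) of the kind formed by acetoacetates and β-diketones. The terminal carbon adds to the N-methoxy-N-methylamide, and the chelated tetrahedral adduct releases the 1,3-diketone only on acidic quench (dianion Claisen acylation). 4 is used crude, because base or silica would trigger premature cyclisation onto the dioxinone.

Step 4
Reactants: 5 atraric acid (methyl 2,4-dihydroxy-3,6-dimethylbenzoate)
Product: 6 methyl 3-bromo-4,6-dihydroxy-2,5-dimethylbenzoate
Conditions: NBS (1.05 equiv), MeCN, 0 °C, dark
Reagents that add atoms: N-bromosuccinimide, O=C1CCC(=O)N1Br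
Why: Electrophilic aromatic bromination at the only unsubstituted ring carbon, which is ortho and para to the two hydroxyls. Cold, dark, polar conditions keep the methyl groups out of play.

Step 5
Reactants: 6 methyl 3-bromo-4,6-dihydroxy-2,5-dimethylbenzoate
Product: 7 methyl 4-acetoxy-3-bromo-6-hydroxy-2,5-dimethylbenzoate
Conditions: Ac2O (1.1 equiv), pyridine, CH2Cl2, 0 °C → rt
Reagents that add atoms: acetic anhydride, CC(=O)OC(C)=O
Why: Acylation of the non-chelated phenol (between methyl and bromine). The other hydroxyl is hydrogen-bonded to the ester carbonyl and stays free with one equivalent of anhydride and pyridine as the only base.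

Step 6
Reactants: 7 methyl 4-acetoxy-3-bromo-6-hydroxy-2,5-dimethylbenzoate
Product: 8 methyl 4-acetoxy-3-bromo-6-methoxy-2,5-dimethylbenzoate
Conditions: MeOH, PPh3, DIAD, THF, 0 °C → rt
Reagents that add atoms: methanol, CO
Why: Mitsunobu etherification methylates the chelated phenol under neutral conditions, so the aryl acetate neither migrates nor cleaves as it could with carbonate and methyl iodide. Attack of the phenoxide on the small methoxyphosphonium centre tolerates the two ortho substituents.

Step 7
Reactants: 8 methyl 4-acetoxy-3-bromo-6-methoxy-2,5-dimethylbenzoate
Product: 9 methyl 4-acetoxy-3-bromo-2,5-bis(bromomethyl)-6-methoxybenzoate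
Conditions: NBS (2.2 equiv), AIBN (cat.), PhCF3, 85 °C
Reagents that add atoms: N-bromosuccinimide, O=C1CCC(=O)N1Br
Why: Wohl–Ziegler radical bromination of both benzylic methyl groups. The ring is fully substituted and deactivated by ester, acetate and bromine, so ionic ring bromination cannot intervene, and each methyl group, flanked by two ortho substituents, resists a second bromination.

Step 8
Reactants: 9 methyl 4-acetoxy-3-bromo-2,5-bis(bromomethyl)-6-methoxybenzoate
Product: 11 4-bromo-5-hydroxy-6-(hydroxymethyl)-7-methoxyisobenzofuran-1(3H)-one, via phthalide acetate 10 (not isolated)
Conditions: H2O–1,4-dioxane, CaCO3, 100 °C; then LiOH, THF–H2O, 0 °C → rt; then 1 M HCl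
Reagents that add atoms: water, O
Why: Neutral solvolysis turns both benzylic bromides into alcohols, and the one ortho to the methyl ester lactonises to the phthalide with loss of methanol. The phenol is still acetylated at this stage, which keeps ortho-quinone methide pathways closed. Aqueous LiOH then removes the acetate (wherever acyl migration has placed it) and acidification recloses any opened lactone.

Step 9
Reactants: 11 4-bromo-5-hydroxy-6-(hydroxymethyl)-7-methoxyisobenzofuran-1(3H)-one
Product: 12 4-bromo-6-{[(tert-butyldimethylsilyl)oxy]methyl}-5-hydroxy-7-methoxyisobenzofuran-1(3H)-one (ring B bromo phthalide phenol)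
Conditions: TBSCl (1.1 equiv), imidazole, DMF, 0 °C
Reagents that add atoms: tert-butyldimethylsilyl chloride, CC(C)(C)[Si](C)(C)Cl
Why: Silylation of the primary alcohol should outpace that of the acidic phenol flanked by bromine and the benzylic carbon. Any aryl silyl ether formed is the most labile Si–O bond and is returned to the phenol by a brief K2CO3/MeOH treatment.

Step 10
Reactants: 4 benzyl 2-(2,2-dimethyl-4-oxo-4H-1,3-dioxin-6-yl)-3,5-dioxohexanoate (diketo dioxinone); 12 ring B bromo phthalide phenol
Product: 15 bromo depside 1-benzyl 3-(4-bromo-6-{[(tert-butyldimethylsilyl)oxy]methyl}-7-methoxy-1-oxo-1,3-dihydroisobenzofuran-5-yl) 2,6-dihydroxy-4-methylbenzene-1,3-dicarboxylate, via acylketene 13 (not isolated), via aryl triketo ester 14 (not isolated)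
Conditions: PhMe, 110 °C, 4 (1.6 equiv) added in portions to concentrated 12; then Et3N, CH2Cl2, rt; dilute HCl work-up
Reagents that add atoms: none
Why: At 110 °C 4 loses acetone by retro-(4+2) fragmentation to acylketene 13, and the phenol of 12 adds to the ketene carbon to give the aryl 3,5,7-triketo ester 14. Et3N then brings about intramolecular aldol addition of the ester α-carbon (C2, between the aryl ester and the C3 ketone) to the C7 methyl ketone, and dehydration with enolisation delivers the aromatic resorcylate 15. The closest known reaction type is the dioxinone thermolysis, ketene trapping by an alcohol or phenol and aldol aromatisation sequence used for resorcylates, which copies polyketide folding. Ring A closes in a 6-(enolexo)-exo-trig aldol mode, and no stereocentre is formed because the transient carbinol is lost on dehydration. The first selectivity needed is intermolecular capture over self-trapping of the ketene by an enol oxygen of its own chain; a concentrated solution of 12, portionwise addition of excess 4 and the absence of any other hydroxyl group serve this. The second is aldol over Claisen ring closure: C2 is doubly activated, the methyl ketone is the only carbonyl outside the enolised tricarbonyl unit, a tertiary amine is too weak to drive attack on the aryl ester, and aromatisation makes the aldol path irreversible. The benzyl ester should not fragment at this temperature as a tert-butyl β-keto ester would, and the bromide, silyl ether, methyl ether and γ-lactone are spectators.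

Step 11
Reactants: 15 bromo depside
Product: 16 protected depsidone (conneotricone benzyl ester carrying the ring B methyl ether and the benzylic tert-butyldimethylsilyl ether)
Conditions: CuI (20 mol %), N,N-dimethylglycine (40 mol %), Cs2CO3, 1,4-dioxane, 90 °C
Reagents that add atoms: none
Why: Intramolecular Ullmann diaryl ether synthesis. The phenoxide next to the depside carbonyl binds monovalent copper (CuI), and oxidative addition into the neighbouring C–Br bond followed by reductive elimination closes the seven-membered ring. The tether offsets the crowding at the bromide, and the second ring A phenol, para to the ester carbon, cannot reach the bromide.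

Step 12
Reactants: 16 protected depsidone
Product: 18 conneotricone, via conneotricone silyl ether 17 (not isolated)
Conditions: BCl3, C6HMe5, CH2Cl2, −78 → 0 °C; then 1 M HCl, THF, rt
Reagents that add atoms: none
Why: BCl3 chelated between the lactone carbonyl and the adjacent methoxyl cleaves that aryl methyl ether, and it cleaves the benzyl ester through its chelated carboxyl, the benzyl cation being taken up by pentamethylbenzene. Dilute aqueous acid then hydrolyses the boron esters and the primary silyl ether. The aryl ester and the γ-lactone should tolerate both stages.

## Compound list

1 | 2,2,6-trimethyl-4H-1,3-dioxin-4-one | CC1=CC(=O)OC(C)(C)O1 | starting material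
2 | benzyl 2-(2,2-dimethyl-4-oxo-4H-1,3-dioxin-6-yl)acetate | O=C(CC1=CC(=O)OC(C)(C)O1)OCc1ccccc1 | intermediate
3 | benzyl 2-(2,2-dimethyl-4-oxo-4H-1,3-dioxin-6-yl)-3-oxobutanoate | CC(=O)C(C(=O)OCc1ccccc1)C1=CC(=O)OC(C)(C)O1 | intermediate
4 | benzyl 2-(2,2-dimethyl-4-oxo-4H-1,3-dioxin-6-yl)-3,5-dioxohexanoate (diketo dioxinone) | CC(=O)CC(=O)C(C(=O)OCc1ccccc1)C1=CC(=O)OC(C)(C)O1 | intermediate
5 | atraric acid (methyl 2,4-dihydroxy-3,6-dimethylbenzoate) | COC(=O)c1c(O)c(C)c(O)cc1C | starting material
6 | methyl 3-bromo-4,6-dihydroxy-2,5-dimethylbenzoate | COC(=O)c1c(O)c(C)c(O)c(Br)c1C | intermediate
7 | methyl 4-acetoxy-3-bromo-6-hydroxy-2,5-dimethylbenzoate | COC(=O)c1c(O)c(C)c(OC(C)=O)c(Br)c1C | intermediate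
8 | methyl 4-acetoxy-3-bromo-6-methoxy-2,5-dimethylbenzoate | COC(=O)c1c(OC)c(C)c(OC(C)=O)c(Br)c1C | intermediate
9 | methyl 4-acetoxy-3-bromo-2,5-bis(bromomethyl)-6-methoxybenzoate | COC(=O)c1c(OC)c(CBr)c(OC(C)=O)c(Br)c1CBr | intermediate
10 | 4-bromo-6-(hydroxymethyl)-7-methoxy-1-oxo-1,3-dihydroisobenzofuran-5-yl acetate (phthalide acetate) | COc1c(CO)c(OC(C)=O)c(Br)c2COC(=O)c12 | intermediate (not isolated)
11 | 4-bromo-5-hydroxy-6-(hydroxymethyl)-7-methoxyisobenzofuran-1(3H)-one | COc1c(CO)c(O)c(Br)c2COC(=O)c12 | intermediate
12 | 4-bromo-6-{[(tert-butyldimethylsilyl)oxy]methyl}-5-hydroxy-7-methoxyisobenzofuran-1(3H)-one (ring B bromo phthalide phenol) | COc1c(CO[Si](C)(C)C(C)(C)C)c(O)c(Br)c2COC(=O)c12 | intermediate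
13 | benzyl 3,5-dioxo-2-(3-oxobutanoyl)pent-4-enoate (acylketene) | CC(=O)CC(=O)C(C(=O)OCc1ccccc1)C(=O)C=C=O | intermediate (not isolated)
14 | 1-benzyl 5-(4-bromo-6-{[(tert-butyldimethylsilyl)oxy]methyl}-7-methoxy-1-oxo-1,3-dihydroisobenzofuran-5-yl) 3-oxo-2-(3-oxobutanoyl)pentanedioate (aryl triketo ester) | CC(=O)CC(=O)C(C(=O)OCc1ccccc1)C(=O)CC(=O)Oc1c(CO[Si](C)(C)C(C)(C)C)c(OC)c2C(=O)OCc2c1Br | intermediate (not isolated)
15 | 1-benzyl 3-(4-bromo-6-{[(tert-butyldimethylsilyl)oxy]methyl}-7-methoxy-1-oxo-1,3-dihydroisobenzofuran-5-yl) 2,6-dihydroxy-4-methylbenzene-1,3-dicarboxylate (bromo depside) | Cc1cc(O)c(C(=O)OCc2ccccc2)c(O)c1C(=O)Oc1c(CO[Si](C)(C)C(C)(C)C)c(OC)c2C(=O)OCc2c1Br | intermediate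
16 | protected depsidone: conneotricone benzyl ester, ring B phenol as methyl ether, benzylic alcohol as tert-butyldimethylsilyl ether | Cc1cc(O)c(C(=O)OCc2ccccc2)c2c1C(=O)Oc1c(CO[Si](C)(C)C(C)(C)C)c(OC)c3c(c1O2)COC3=O | intermediate
17 | conneotricone tert-butyldimethylsilyl ether (benzylic alcohol silylated, all else free) | Cc1cc(O)c(C(=O)O)c2c1C(=O)Oc1c(CO[Si](C)(C)C(C)(C)C)c(O)c3c(c1O2)COC3=O | intermediate (not isolated)
18 | conneotricone | Cc1cc(O)c(C(=O)O)c2c1C(=O)Oc1c(CO)c(O)c3c(c1O2)COC3=O | target

## Step count and least certain steps

Total: 12 steps. Longest linear sequence: 9 steps (steps 4 to 12, from 5). The three-step branch from 1 (steps 1 to 3) joins at step 10.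

**Step 10 (key step).** The ketene may be consumed by an enol oxygen of its own chain (pyranone formation) faster than the crowded phenol captures it. After capture the chain may close in the Claisen sense with expulsion of the aryloxide, and slow thermal fragmentation of the benzyl β-keto ester cannot be excluded. The fallback reverses the order of events and sets out from 4 and 12. Et3N in CH2Cl2 closes ring A first, by aldol addition of the dioxinone α-carbon to the methyl ketone and dehydration, to give the ring A acetonide benzyl 7-hydroxy-2,2,5-trimethyl-4-oxo-4H-benzo[d][1,3]dioxine-8-carboxylate F1. The sodium phenoxide of 12 (NaH, THF) then opens F1 at its carbonyl with loss of acetone, the known transesterification of salicylate acetonides, and acidification returns to the route at 15.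

**Step 11.** Oxidative addition at a bromide flanked on both sides may be slow. Under carbonate at 90 °C the depside may undergo acyl transfer or a Smiles-type aryl migration, and protodebromination may compete. The fallback reverses the polarity of ring B and sets out from 15. Miyaura borylation (bis(pinacolato)diboron, PdCl2(dppf), KOAc, dioxane, 80 °C) gives the pinacol boronate of the depside F2. An intramolecular Chan–Lam etherification (Cu(OAc)2 catalytic under air, pyridine, CH2Cl2, rt) then closes the ring without strong base or heat and returns to the route at 16.

**Step 3.** Formation of the dianion may be incomplete, the carbanion may attack another molecule of the substrate, and 4 may cyclise during work-up. The fallback sets out from 2 and bypasses 3. The lithium enolate of 2 (LiHMDS, THF, −78 °C) is C-acetoacetylated directly by ring opening of diketene, the known acetoacetylation of stabilised enolates, and the acidic quench returns to the route at 4. No new compound is made.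

**Step 8.** Solvolysis at the hindered benzylic positions may stall. Once the phenol is unmasked next to a benzylic leaving group, an ortho-quinone methide can form and oligomerise. The fallback sets out from 9 and replaces solvolysis by carboxylate displacement. KOAc in DMF at 50 °C gives the triacetate methyl 4-acetoxy-2,5-bis(acetoxymethyl)-3-bromo-6-methoxybenzoate F3. Aqueous LiOH in THF (water as the only nucleophile) followed by HCl cleaves all three acetates and closes the lactone, returning to the route at 11.

**Step 12.** Under the Lewis acid the benzylic C–O bond may ionise with capture of chloride, the benzyl cation may alkylate ring A, and a large excess of BCl3 may attack the seven-membered ester. The fallback separates the deprotections and sets out from 16. Hydrogenolysis (H2, Pd/C, EtOAc) removes the benzyl ester to give the depsidone acid F4, still methylated and silylated. A small excess of BCl3 at −78 °C then has only the chelated methyl ether to cleave and no benzyl cation to generate. This returns to the route at 17, which is hydrolysed to 18 as in step 12.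

## Further compounds

F1 | step 10 | benzyl 7-hydroxy-2,2,5-trimethyl-4-oxo-4H-benzo[d][1,3]dioxine-8-carboxylate (ring A acetonide) | Cc1cc(O)c(C(=O)OCc2ccccc2)c2OC(C)(C)OC(=O)c12
F2 | step 11 | pinacol boronate of the depside (15 with the bromine replaced by 4,4,5,5-tetramethyl-1,3,2-dioxaborolan-2-yl) | Cc1cc(O)c(C(=O)OCc2ccccc2)c(O)c1C(=O)Oc1c(CO[Si](C)(C)C(C)(C)C)c(OC)c2C(=O)OCc2c1B1OC(C)(C)C(C)(C)O1
F0 | step 3 | none | none
F3 | step 8 | methyl 4-acetoxy-2,5-bis(acetoxymethyl)-3-bromo-6-methoxybenzoate | COC(=O)c1c(OC)c(COC(C)=O)c(OC(C)=O)c(Br)c1COC(C)=O
F4 | step 12 | depsidone acid (16 with the benzyl ester replaced by the free carboxylic acid) | Cc1cc(O)c(C(=O)O)c2c1C(=O)Oc1c(CO[Si](C)(C)C(C)(C)C)c(OC)c3c(c1O2)COC3=O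
A1 | alternative 1 | 5-(tert-butyldiphenylsilyloxy)-1-methoxy-1,3-bis(trimethylsilyloxy)penta-1,3-diene | COC(O[Si](C)(C)C)=CC(O[Si](C)(C)C)=CCO[Si](c1ccccc1)(c1ccccc1)C(C)(C)C
A2 | alternative 1 | 1-benzyl 3-methyl 2-[(1-acetoxy-4,4-dimethoxy-2-oxobut-3-en-3-yl)oxy]-6-(benzyloxy)-4-methylbenzene-1,3-dicarboxylate (2-aryloxy dielectrophile) | CC(=O)OCC(=O)C(Oc1c(C(=O)OC)c(C)cc(OCc2ccccc2)c1C(=O)OCc1ccccc1)=C(OC)OC
A3 | alternative 1 | diaryl ether with ring B formed | COC(=O)c1c(O)c(CO[Si](c2ccccc2)(c2ccccc2)C(C)(C)C)c(OC)c(Oc2c(C(=O)OC)c(C)cc(OCc3ccccc3)c2C(=O)OCc2ccccc2)c1COC(C)=O
A4 | alternative 2 | protected depsidone carboxylic acid with a free ortho C–H on ring B | Cc1cc(OC)c(C(=O)OCc2ccccc2)c2c1C(=O)Oc1c(CO[Si](C)(C)C(C)(C)C)c(OC)c(C(=O)O)cc1O2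
A5 | alternative 2 | protected depsidone with phthalide | Cc1cc(OC)c(C(=O)OCc2ccccc2)c2c1C(=O)Oc1c(CO[Si](C)(C)C(C)(C)C)c(OC)c3c(c1O2)COC3=O
A6 | alternative 3 | 6-(tert-butyldimethylsilyloxy)hexa-2,4-diyn-1-yl 3-[isopropoxy(dimethyl)silyl]prop-2-ynoate | CC(C)O[Si](C)(C)C#CC(=O)OCC#CC#CCO[Si](C)(C)C(C)(C)C
A7 | alternative 3 | benzyne fused to the butenolide (aryne bond between the carbons next to the silyloxymethyl group and the lactone methylene) | CC(C)O[Si](C)(C)C1=C(CO[Si](C)(C)C(C)(C)C)C#CC2=C1C(=O)OC2
A8 | alternative 3 | 3-(tert-butoxycarbonyl)-2,4-dihydroxy-6-methylbenzoic acid (ring A acid) | Cc1cc(O)c(C(=O)OC(C)(C)C)c(O)c1C(=O)O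
A9 | alternative 3 | depside with ring B and phthalide formed | Cc1cc(O)c(C(=O)OC(C)(C)C)c(O)c1C(=O)Oc1cc2COC(=O)c2c([Si](C)(C)OC(C)C)c1CO[Si](C)(C)C(C)(C)C
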